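The data stem from a simulated flask from invented constants; the scatter is artificial.

| flask | left-handed substrate | right-handed substrate | solid reagent | remark | time |
|---|---|---|---|---|---|
| autumn | 0.21 M | 0.21 M | 0.42 M | run made earlier |  |
| summer | 0.21 M | 0.21 M | 0.95 M | run made earlier |  |
| flask | 0.21 M | 0.21 M | 0.630 M |  | 2.5 h |

- autumn (time / h: left-handed product / %): 0.250: 0.9; 0.417: 2.0; 0.833: 0.6; 1.50: 2.3; 3.00: 8.8
- summer (time / h: left-handed product / %): 0.250: 0; 0.833: 1.6; 1.33: 2.1; 2.00: 4.7; 3.00: 8.8

(scatter of a reading: 1 percentage point)

- partner is single-handed; left-handed substrate and right-handed substrate are mirror images of each other, charged as a racemate, each of them at the stated concentration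
- given per volume of solution although it is solid: solid reagent
- at the start none of the solid reagent is in solution
- partner is what solid reagent becomes in solution
- the handed part of partner does not stay in what it makes, so the products of the two hands are mirror images too

* how much left-handed product there is at 2.5 h, in percent of the left-handed substrate and right-handed substrate together charged
* concentration of partner in solution at 2.5 h, in percent of saturation

Early times say little: the first autumn reading of left-handed product is 0.9% of the charge at 0.250 h, and a reading scatters by 1 percentage point. So the logarithms go to the late readings. From 1.50 h to 3.00 h the autumn product climbs from 2.3% to 8.8%. The time exponent, powers of ten gained by product per power of ten gained by time, is 1.94. Near 2, it reads as a product rate climbing with time. The flask, read at 2.5 h, is then reckoned at 0.703 of the last autumn reading, which is 6.18%.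

One number serves if the solid charge stays out of it. The summer run, with 2.26 times the autumn solid, also ends at 8.8%. Its exponent from 1.33 h is 1.76, which gives the flask 6.38%. The two reckonings part by 0.2 points. The flask's solid charge lies between those of the two runs, and the reckoning stands at 6.18%.

The forecast gives 6.3%, above that reckoning, and partner at 35% of saturation, holding that “Solid loading therefore doesn't matter”.

The flask gives 6.38% of the charge as left-handed product, with partner at 32.1% of saturation. At 3.00 h the autumn run, without scatter, holds 8.24%, and the flask's solid charge in its place gives 8.24%.

    partner + left-handed substrate → left-handed product (k = 0.0509 M⁻¹ min⁻¹)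
    partner + right-handed substrate → right-handed product (k = 4.34 × 10⁻⁴ M⁻¹ min⁻¹)
    left-handed substrate ⇌ achiral form (K = 0.360, k = 0.00733 min⁻¹)
    right-handed substrate ⇌ achiral form (K = 0.360, k = 0.00733 min⁻¹)
    solid reagent ⇌ partner, rate k5*(cs5 - [partner]) while solid is left; crystals form when [partner] > cs5 (solubility = 0.100 M, k = 0.00498 min⁻¹)

Against the last autumn reading the flask stands at 0.725, where the exponent gave 0.703. Read at 1.0 h, the same flask gets 1.04% from the exponent and holds 1.51%.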